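The C3' carbinol is traced back to an isopropenyl ketone. The C5'–C6' bond (chain CH2 to the C(=CH2) carbon) is then cut to an ethynyl carbinol and a vinyl carbinol, C4–Br and C3–Cl go back to a C3–C4 epoxide and alkene, the alkyne CH goes back to a CH2OH carbon, and the ring opens to isoprene and methyl propiolate.
Enabling feature: C6' is a 1,1-disubstituted alkene carbon held between the tertiary ring carbinol C1 and a CH2–CH2–C3'(O) chain. This is the branched product pattern of a terminal alkyne on C1 and the vinyl group of an allylic alcohol in a ruthenium Alder-ene/redox coupling.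
Forward order: the cyclohexane ring is closed first (Diels–Alder), C1 is oxygenated and trimmed to the ethynyl carbinol with the C1–C6 and C3–C4 epoxides serving only as relays, both halogens go onto this compact alkyne, and the six-carbon chain fragment is joined last with no further ring closure.
Stereochemistry: C1 comes from a Sharpless epoxidation with L-(+)-tartrate, C3 from a hydroxyl-directed epoxidation followed by SN2 inversion with chloride, C4 from bromide capture of the tertiary cation opposite to the C3–Cl bond (net retention), and C3' from a CBS reduction with the (S)-oxazaborolidine.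
The slim ethynyl group tolerates the axial position on C1, so chloride at C3 and bromide at C4 can both enter along trans-diaxial paths before the bulky chain biases the ring the other way.

Key step: step 13

Remark: ring locants C1 to C6 are those of the target (C1 carbinol, C3 CHCl, C4 CBrCH3) and are kept for every intermediate in the explanatory lines; primed locants belong to the heptadienol chain (C3' carbinol, C6' the C(=CH2) carbon).

Step 1
Reactants: 1 isoprene; 2 methyl propiolate
Product: 3 methyl 4-methylcyclohexa-1,4-diene-1-carboxylate
Conditions: EtAlCl2 (0.2 equiv), 1 (2 equiv), toluene, 0 °C → rt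
Reagents that add atoms: none
Why: Lewis-acid-accelerated Diels–Alder reaction in which aluminium coordination to the ester polarises the alkyne so that its unsubstituted carbon pairs with C1 of isoprene, the diene terminus with the largest HOMO coefficient, which should favour the 1,4-disubstituted ("para") cyclohexadiene and closes the only carbocycle of the target without creating a stereocentre.

Step 2
Reactants: 3 methyl 4-methylcyclohexa-1,4-diene-1-carboxylate
Product: 4 (4-methylcyclohexa-1,4-dien-1-yl)methanol
Conditions: iBu2AlH (2.3 equiv), CH2Cl2, −78 → 0 °C; aq. potassium sodium tartrate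
Reagents that add atoms: none
Why: Ester reduction with iBu2AlH is a clean 1,2-reduction of conjugated esters that should stop at the achiral allylic alcohol and leave both alkenes of the skipped diene in place.

Step 3
Reactants: 4 (4-methylcyclohexa-1,4-dien-1-yl)methanol
Product: 5 [(1S,6S)-4-methyl-7-oxabicyclo[4.1.0]hept-3-en-1-yl]methanol
Conditions: Ti(OiPr)4 (10 mol %), diethyl L-(+)-tartrate (12 mol %), t-BuOOH (1.5 equiv, decane), 4 Å molecular sieves, CH2Cl2, −20 °C
Reagents that add atoms: tert-butyl hydroperoxide, CC(C)(C)OO
Why: Sharpless asymmetric epoxidation, in which only the C1=C6 alkene allylic to the titanium-bound carbinol is oxidised while the remote C3=C4 alkene is ignored, and in which the L-(+)-tartrate delivers oxygen in the same sense that turns E-configured 2-alken-1-ols into (2S,3S)-epoxy alcohols, so that the C1–O bond of the target is set as (1S) together with a sacrificial (6S) centre.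

Step 4
Reactants: 5 [(1S,6S)-4-methyl-7-oxabicyclo[4.1.0]hept-3-en-1-yl]methanol
Product: 6 (S)-1-(hydroxymethyl)-4-methylcyclohex-3-en-1-ol
Conditions: LiAlH4 (1.5 equiv), THF, 0 °C → rt; aq. NaOH work-up
Reagents that add atoms: none
Why: Hydride opening of a trisubstituted epoxide by SN2 attack at its less hindered secondary carbon C6 gives the 1,2-diol, the C1–O bond is never broken so C1 keeps its configuration, and the C6 stereocentre disappears as a CH2 group.

Step 5
Reactants: 6 (S)-1-(hydroxymethyl)-4-methylcyclohex-3-en-1-ol
Product: 7 (S)-1-hydroxy-4-methylcyclohex-3-ene-1-carbaldehyde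
Conditions: 2-iodoxybenzoic acid (IBX, 1.5 equiv), DMSO, rt; crude aldehyde carried on after extraction
Reagents that add atoms: none
Why: Oxidation with 2-iodoxybenzoic acid converts 1,2-diols into α-hydroxy carbonyl compounds without glycol cleavage, only the primary alcohol can react, and the fully substituted C1 cannot epimerise.

Step 6
Reactants: 7 (S)-1-hydroxy-4-methylcyclohex-3-ene-1-carbaldehyde
Product: 8 (S)-1-ethynyl-4-methylcyclohex-3-en-1-ol
Conditions: dimethyl (1-diazo-2-oxopropyl)phosphonate (1.3 equiv), K2CO3 (2 equiv), MeOH, 0 °C → rt
Reagents that add atoms: dimethyl (1-diazo-2-oxopropyl)phosphonate, COP(=O)(OC)C(=[N+]=[N-])C(C)=O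
Why: Ohira–Bestmann variant of the Seyferth–Gilbert homologation, in which the diazophosphonate anion released by methanolysis adds to the aldehyde and loss of phosphate and nitrogen with a 1,2-hydrogen shift leaves the terminal alkyne under carbonate conditions mild enough for the free tertiary alcohol, C1 being a spectator.

Step 7
Reactants: 8 (S)-1-ethynyl-4-methylcyclohex-3-en-1-ol
Product: 9 (1S,3S,6R)-3-ethynyl-6-methyl-7-oxabicyclo[4.1.0]heptan-3-ol (epoxide cis to the hydroxyl)
Conditions: VO(acac)2 (2 mol %), t-BuOOH (1.3 equiv, decane), toluene, 0 °C → rt
Reagents that add atoms: tert-butyl hydroperoxide, CC(C)(C)OO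
Why: Hydroxyl-directed vanadium/alkyl hydroperoxide epoxidation of a homoallylic cyclohexenol, in which the pseudoaxial C1 alkoxide binds the vanadium peroxide and hands oxygen to its own face of the C3=C4 alkene, as established for terpinen-4-ol-type substrates, so that the epoxide carbons C3 and C4 are set cis to the C1 hydroxyl while the alkyne stays inert.

Step 8
Reactants: 9 (1S,3S,6R)-3-ethynyl-6-methyl-7-oxabicyclo[4.1.0]heptan-3-ol
Product: 10 (1S,3S,6R)-3-ethynyl-6-methyl-7-oxabicyclo[4.1.0]heptan-3-yl acetate
Conditions: Ac2O (3 equiv), Et3N (4 equiv), 4-(dimethylamino)pyridine (0.2 equiv), CH2Cl2, rt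
Reagents that add atoms: acetic anhydride, CC(=O)OC(C)=O
Why: Nucleophile-catalysed acylation works on unhindered tertiary propargylic alcohols and leaves the epoxide alone, and the acetate is needed so that the C1 oxygen can neither bridge to C4 as a bicyclic ether nor ionise in the acidic steps that follow.

Step 9
Reactants: 10 (1S,3S,6R)-3-ethynyl-6-methyl-7-oxabicyclo[4.1.0]heptan-3-yl acetate
Product: 11 (1S,3R,4R)-3-chloro-1-ethynyl-4-hydroxy-4-methylcyclohexyl acetate
Conditions: LiCl (5 equiv), AcOH (3 equiv), THF, rt
Reagents that add atoms: lithium chloride, [Li+].[Cl-]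
Why: SN2 halohydrin formation obeying the trans-diaxial (Fürst–Plattner) rule, in which, with only lithium ion and acetic acid as activators, chloride attacks the less substituted C3 from the face opposite to the epoxide oxygen through the half-chair that keeps the slim ethynyl group axial and the acetate equatorial, which inverts C3 to (3R) and leaves the C4–O bond and hence the C4 configuration untouched.

Step 10
Reactants: 11 (1S,3R,4R)-3-chloro-1-ethynyl-4-hydroxy-4-methylcyclohexyl acetate
Product: 12 (1S,3R,4R)-4-bromo-3-chloro-1-ethynyl-4-methylcyclohexyl acetate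
Conditions: Me3SiBr (3 equiv), CH2Cl2, −20 → 0 °C
Reagents that add atoms: bromotrimethylsilane, C[Si](C)(C)Br
Why: SN1-type bromination of a tertiary alcohol with Me3SiBr under neighbouring-chlorine participation, in which the axial-ethynyl chair places the C3–Cl bond antiperiplanar to the activated C4–O bond, ionisation gives a chlorine-bridged or chlorine-shielded tertiary cation, and bromide enters at the more substituted C4 from the face opposite to chlorine, which returns the halogen to the side the oxygen left (net retention, 4R, Br trans to Cl) while the electron-poor C1 acetate stays in place.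

Step 11
Reactants: 12 (1S,3R,4R)-4-bromo-3-chloro-1-ethynyl-4-methylcyclohexyl acetate
Product: 13 (1S,3R,4R)-4-bromo-3-chloro-1-ethynyl-4-methylcyclohexan-1-ol
Conditions: iBu2AlH (2.5 equiv), CH2Cl2, −78 °C; aq. potassium sodium tartrate
Reagents that add atoms: none
Why: Reductive cleavage of the hindered acetate with iBu2AlH at low temperature is a non-basic ester reduction that should spare the tertiary bromide, the secondary chloride and the terminal alkyne, where alkoxide or hydroxide could provoke E2 loss of HBr, and it touches no stereocentre.

Step 12
Reactants: 14 methacrolein; 15 vinylmagnesium bromide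
Product: 16 2-methylpenta-1,4-dien-3-ol (racemic)
Conditions: THF, −78 → 0 °C; aq. NH4Cl
Reagents that add atoms: none
Why: Grignard 1,2-addition to an enal gives the bis-allylic alcohol directly, and the racemate suffices because its carbinol centre is destroyed in step 13.

Step 13
Reactants: 13 (1S,3R,4R)-4-bromo-3-chloro-1-ethynyl-4-methylcyclohexan-1-ol; 16 2-methylpenta-1,4-dien-3-ol (racemic)
Product: 18 6-[(1S,3R,4R)-4-bromo-3-chloro-1-hydroxy-4-methylcyclohexyl]-2-methylhepta-1,6-dien-3-one, via trienol tautomer 17 (not isolated)
Conditions: [CpRu(MeCN)3]PF6 (10 mol %), 16 (2.5 equiv), acetone, rt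
Reagents that add atoms: none
Why: The cationic CpRu fragment (divalent ruthenium) sheds acetonitrile, binds the alkyne of 13 and the vinyl group of 16 and couples them oxidatively to a ruthenacyclopentene (tetravalent ruthenium) in which the internal alkyne carbon is bonded to the terminal vinyl carbon, after which β-hydride elimination of the carbinol C–H and C–H reductive elimination release trienol 17, which tautomerises to enone 18. The closest known reaction type is the ruthenium-catalysed Alder-ene-type addition of terminal alkynes, tertiary propargylic alcohols included, to allylic alcohols, which gives γ,δ-unsaturated carbonyl compounds carrying a 1,1-disubstituted alkene. No ring of the product is closed (the five-membered metallacycle is transient) and no stereocentre is created, since the racemic carbinol centre of 16 is erased and C1, C3 and C4 are untouched. The step needs branched rather than linear regiochemistry, which the free C1 hydroxyl should secure by coordinating to ruthenium and steering C–C bond formation to the substituted alkyne carbon, and it needs reaction at the vinyl rather than the isopropenyl group of 16, which follows from the inertness of 1,1-disubstituted alkenes in this coupling. It also needs survival of the tertiary bromide and the secondary chloride, which a neutral medium at room temperature, free of base and external nucleophile, should allow. The excess of 16 covers its competing redox isomerisation.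

Step 14
Reactants: 18 6-[(1S,3R,4R)-4-bromo-3-chloro-1-hydroxy-4-methylcyclohexyl]-2-methylhepta-1,6-dien-3-one
Product: 19 (3R)-6-[(1S,3R,4R)-4-bromo-3-chloro-1-hydroxy-4-methylcyclohexyl]-2-methylhepta-1,6-dien-3-ol (target)
Conditions: (S)-Me-CBS [(S)-1-methyl-3,3-diphenyltetrahydro-1H,3H-pyrrolo[1,2-c][1,3,2]oxazaborole] (0.3 equiv), catecholborane (2.5 equiv), toluene, −78 °C; MeOH, then aq. NaHCO3
Reagents that add atoms: none
Why: Corey–Bakshi–Shibata reduction, in which the ketone binds to the catalyst boron with the larger isopropenyl group turned away and takes hydride from the nitrogen-bound borane on one face, so that the (S)-catalyst should give the (3R)-alcohol in the same sense as acetophenone gives (R)-1-phenylethanol, independently of the remote ring centres, while catecholborane at −78 °C avoids hydroboration of the two 1,1-disubstituted alkenes.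

Compound list
1 | isoprene (2-methylbuta-1,3-diene) | C=CC(C)=C | starting material
2 | methyl propiolate | C#CC(=O)OC | starting material
3 | methyl 4-methylcyclohexa-1,4-diene-1-carboxylate | COC(=O)C1=CCC(C)=CC1 | intermediate
4 | (4-methylcyclohexa-1,4-dien-1-yl)methanol | OCC1=CCC(C)=CC1 | intermediate
5 | [(1S,6S)-4-methyl-7-oxabicyclo[4.1.0]hept-3-en-1-yl]methanol | OC[C@@]12CC=C(C)C[C@@H]1O2 | intermediate
6 | (S)-1-(hydroxymethyl)-4-methylcyclohex-3-en-1-ol | OC[C@]1(O)CCC(C)=CC1 | intermediate
7 | (S)-1-hydroxy-4-methylcyclohex-3-ene-1-carbaldehyde | O=C[C@]1(O)CCC(C)=CC1 | intermediate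
8 | (S)-1-ethynyl-4-methylcyclohex-3-en-1-ol | C#C[C@]1(O)CCC(C)=CC1 | intermediate
9 | (1S,3S,6R)-3-ethynyl-6-methyl-7-oxabicyclo[4.1.0]heptan-3-ol | C#C[C@]1(O)CC[C@@]2(C)O[C@H]2C1 | intermediate
10 | (1S,3S,6R)-3-ethynyl-6-methyl-7-oxabicyclo[4.1.0]heptan-3-yl acetate | C#C[C@]1(OC(C)=O)CC[C@@]2(C)O[C@H]2C1 | intermediate
11 | (1S,3R,4R)-3-chloro-1-ethynyl-4-hydroxy-4-methylcyclohexyl acetate | C#C[C@]1(OC(C)=O)CC[C@@](C)(O)[C@H](Cl)C1 | intermediate
12 | (1S,3R,4R)-4-bromo-3-chloro-1-ethynyl-4-methylcyclohexyl acetate | C#C[C@]1(OC(C)=O)CC[C@@](C)(Br)[C@H](Cl)C1 | intermediate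
13 | (1S,3R,4R)-4-bromo-3-chloro-1-ethynyl-4-methylcyclohexan-1-ol | C#C[C@]1(O)CC[C@@](C)(Br)[C@H](Cl)C1 | intermediate
14 | methacrolein | C=C(C)C=O | starting material
15 | vinylmagnesium bromide | C=C[Mg]Br | starting material
16 | 2-methylpenta-1,4-dien-3-ol (racemic) | C=CC(O)C(C)=C | intermediate
17 | 6-[(1S,3R,4R)-4-bromo-3-chloro-1-hydroxy-4-methylcyclohexyl]-2-methylhepta-1,3,6-trien-3-ol (enol, not isolated) | C=C(C)C(O)=CCC(=C)[C@]1(O)CC[C@@](C)(Br)[C@H](Cl)C1 | intermediate
18 | 6-[(1S,3R,4R)-4-bromo-3-chloro-1-hydroxy-4-methylcyclohexyl]-2-methylhepta-1,6-dien-3-one | C=C(C)C(=O)CCC(=C)[C@]1(O)CC[C@@](C)(Br)[C@H](Cl)C1 | intermediate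
19 | (3R)-6-[(1S,3R,4R)-4-bromo-3-chloro-1-hydroxy-4-methylcyclohexyl]-2-methylhepta-1,6-dien-3-ol | C=C(C)[C@H](O)CCC(=C)[C@]1(O)CC[C@@](C)(Br)[C@H](Cl)C1 | target

Total step count: 14.
Longest linear sequence: 13 steps (steps 1 to 11, then 13 and 14); step 12 is a one-step side branch.

Steps most likely to fail

Step 10. The β-chlorine slows heterolysis of the C4–O bond, proton loss from the cation can outrun bromide capture, and weak chlorine bridging can let bromide approach from the wrong face. The fallback sets out from 11 and comes back at 12, and it separates C–O cleavage from C–Br formation. Dehydration of 11 with SOCl2 in pyridine at 0 °C, an anti elimination of the axial chlorosulfite toward C5, would give (1S,5R)-5-chloro-1-ethynyl-4-methylcyclohex-3-en-1-yl acetate F1. Markovnikov addition of anhydrous HBr in CH2Cl2 at −40 °C to its trisubstituted alkene is far faster than addition to the terminal alkyne. It would regenerate the cation in a bromide-rich medium and deliver bromide axially at C4, anti to the allylic C–Cl bond, to give 12.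

Step 13. The fully substituted propargylic carbon may push C–C bond formation to the alkyne terminus and erode the branched regioselectivity. Redox isomerisation may also consume the allylic alcohol, and the Lewis acidic ruthenium cation may slowly ionise the C–Br bond. The fallback sets out from 13 and comes back at 18, and it makes the same C5'–C6' bond by oxidative-addition chemistry.
- Markovnikov hydrosilylation of 13 with Et3SiH and [Cp*Ru(MeCN)3]PF6 in CH2Cl2 at 0 °C would give (1S,3R,4R)-4-bromo-3-chloro-4-methyl-1-[1-(triethylsilyl)ethenyl]cyclohexan-1-ol F2.
- Iododesilylation with N-iodosuccinimide in MeCN/(CF3)2CHOH at 0 °C would give (1S,3R,4R)-4-bromo-3-chloro-1-(1-iodoethenyl)-4-methylcyclohexan-1-ol F3.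
- A ligand-free Heck reaction of F3 with dienol 16 (Pd(OAc)2, Bu4NCl, NaHCO3, DMF, rt) would give 18. The alkenylpalladium species adds to the vinyl terminus and β-hydride elimination runs toward the carbinol.

Step 9. Partial cationic character under acid activation may divert chloride to the tertiary C4 or trigger a hydride shift of the epoxide to a ketone. The fallback sets out from 8, bypasses 9 and 10 and comes back at 11, and it reverses the polarity of the chlorine source. Acetylation of 8 (Ac2O, Et3N, 4-(dimethylamino)pyridine, CH2Cl2) would give (S)-1-ethynyl-4-methylcyclohex-3-en-1-yl acetate F4. Electrophilic chlorohydroxylation with trichloroisocyanuric acid in aqueous acetone at 0 °C would then place water on the tertiary C4 and chlorine on C3 by Markovnikov, anti and trans-diaxial addition. The electronic bias that endangers step 9 now secures the regiochemistry. Facial selectivity would rest only on the modest preference for the axial-ethynyl half-chair and would have to be completed by chromatography before 11 is carried on.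

Further compounds
F1 | step 10 | (1S,5R)-5-chloro-1-ethynyl-4-methylcyclohex-3-en-1-yl acetate | C#C[C@]1(OC(C)=O)CC=C(C)[C@H](Cl)C1
F2 | step 13 | (1S,3R,4R)-4-bromo-3-chloro-4-methyl-1-[1-(triethylsilyl)ethenyl]cyclohexan-1-ol | C=C([Si](CC)(CC)CC)[C@]1(O)CC[C@@](C)(Br)[C@H](Cl)C1
F3 | step 13 | (1S,3R,4R)-4-bromo-3-chloro-1-(1-iodoethenyl)-4-methylcyclohexan-1-ol | C=C(I)[C@]1(O)CC[C@@](C)(Br)[C@H](Cl)C1
F4 | step 9 | (S)-1-ethynyl-4-methylcyclohex-3-en-1-yl acetate | C#C[C@]1(OC(C)=O)CCC(C)=CC1
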